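**Plan** (numbering used throughout: ring carbons C1 ketone, C2, C3 carbinol, C4 methyl-bearing, C5, C6 lactone carbinol, C7 ring fusion, C8 ester carbinol, C9, C10 acetoxy carbon; lactone carbons C11, which bears the methylene C13, and C12 carbonyl)
1. Cuts, in retrosynthetic order: the C8 ester (angelic acid, attached with inversion); the ring bond C7–C8 (intramolecular chromium allylation); C2–C3 (Mukaiyama aldol between butenolide aldehyde fragment A, C3–C7 with C11–C13, and methyl ketone fragment B, C1, C2, C8–C10).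
2. Forward: the butenolide ring (O, C12, C11, C7, C6) is made first, the chain is joined at C2–C3, and the ten-membered carbocycle is closed last.
3. Enabling feature: the exocyclic methylene C13 on lactone carbon C11 next to the ring-fusion carbon C7. Written as C13H2Br–C11=C7 inside a butenolide it is an allyl bromide whose γ-carbon is C7, with the C8 aldehyde held eight atoms away from C6.
4. Stereochemistry: C4 and C10 are bought ((R)-3-bromo-2-methylpropan-1-ol; (S)-lactic acid, allylated with retention). C6 is set by catalytic transfer hydrogenation and C3 by Felkin control from C4. C7 and C8 are set together in the ring closure, relayed from C6 through the butenolide; C8 arises epimeric and is inverted at the esterification.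
5. Helpers: PMB on O13 (exchanged for bromide before ring closure) and TES on O3 (removed last).

Key step: step 20

Remark: the closed chair transition state of the chromium allylation is taken to give the 7,8-anti alcohol (8S); the route is built on that outcome.

**Fragment A**

Step 1
Reactants: 1 (R)-3-bromo-2-methylpropan-1-ol
Product: 2 (R)-(3-bromo-2-methylpropoxy)(tert-butyl)dimethylsilane
Conditions: TBSCl, imidazole, CH2Cl2, 0 °C to rt
Reagents that add atoms: tert-butyldimethylsilyl chloride, CC(C)(C)[Si](C)(C)Cl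
Why: Standard silylation of the primary alcohol (the future C3 oxygen) so that the bromide end (future C5) can be metallated; the purchased C4 stereocentre is not touched.

Step 2
Reactants: 3 1-methoxy-4-[(prop-2-yn-1-yloxy)methyl]benzene
Product: 5 N-methoxy-4-[(4-methoxyphenyl)methoxy]-N-methylbut-2-ynamide, via lithium acetylide 4 (not isolated)
Conditions: n-BuLi, THF, −78 °C; then ClC(O)N(OMe)Me, −78 to 0 °C
Reagents that add atoms: N-methoxy-N-methylcarbamoyl chloride, CON(C)C(Cl)=O
Why: Deprotonation of the terminal alkyne and C-acylation of the lithium acetylide with the carbamoyl chloride is the usual route to alkynyl Weinreb amides; the PMB ether carries the future C13 oxygen.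

Step 3
Reactants: 2 (R)-(3-bromo-2-methylpropoxy)(tert-butyl)dimethylsilane; 5 N-methoxy-4-[(4-methoxyphenyl)methoxy]-N-methylbut-2-ynamide
Product: 7 (6S)-7-[(tert-butyldimethylsilyl)oxy]-1-[(4-methoxyphenyl)methoxy]-6-methylhept-2-yn-4-one, via Grignard reagent 6 (not isolated)
Conditions: Mg, THF, 40 °C; then 5, THF, −40 to 0 °C; cold aq. NH4Cl quench
Reagents that add atoms: none
Why: Weinreb ketone synthesis: the Grignard reagent adds once to the amide because the magnesium-chelated tetrahedral intermediate survives until the cold quench, giving the ynone with C5–C6 formed and C4 unchanged.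

Step 4
Reactants: 7 (6S)-7-[(tert-butyldimethylsilyl)oxy]-1-[(4-methoxyphenyl)methoxy]-6-methylhept-2-yn-4-one
Product: 8 (4R,6S)-7-[(tert-butyldimethylsilyl)oxy]-1-[(4-methoxyphenyl)methoxy]-6-methylhept-2-yn-4-ol
Conditions: RuCl[(R,R)-TsDPEN](p-cymene) (2 mol %), i-PrOH, rt
Reagents that add atoms: none
Why: Noyori–Ikariya asymmetric transfer hydrogenation of an alkynyl ketone; the (R,R)-catalyst should deliver hydride to the face that gives the (R)-propargylic alcohol (alkynyl in the role of the aryl group of aryl ketones), so C6 is set by the catalyst and not by the remote C4.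

Step 5
Reactants: 8 (4R,6S)-7-[(tert-butyldimethylsilyl)oxy]-1-[(4-methoxyphenyl)methoxy]-6-methylhept-2-yn-4-ol
Product: 10 (2Z,4R,6S)-7-[(tert-butyldimethylsilyl)oxy]-2-iodo-1-[(4-methoxyphenyl)methoxy]-6-methylhept-2-en-4-ol, via cyclic vinylalanate 9 (not isolated)
Conditions: NaAlH2(OCH2CH2OMe)2, THF, 0 °C; then I2, THF, −78 °C
Reagents that add atoms: iodine, II
Why: Hydroxyl-directed trans-hydroalumination of the propargylic alcohol (hydride to the proximal C7, aluminium to C11 in a five-membered alanate) followed by iodinolysis with retention gives the vinyl iodide with iodine cis to the carbinol; low temperature should suppress loss of the allylic PMB-oxy group from the alanate.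

Step 6
Reactants: 10 (2Z,4R,6S)-7-[(tert-butyldimethylsilyl)oxy]-2-iodo-1-[(4-methoxyphenyl)methoxy]-6-methylhept-2-en-4-ol
Product: 11 (5R)-5-[(2S)-3-[(tert-butyldimethylsilyl)oxy]-2-methylpropyl]-3-{[(4-methoxyphenyl)methoxy]methyl}furan-2(5H)-one
Conditions: PdCl2(PPh3)2 (5 mol %), CO (1 atm), K2CO3, THF, rt
Reagents that add atoms: carbon monoxide, [C-]#[O+]
Why: Palladium-catalysed carbonylative lactonisation: oxidative addition of zerovalent palladium (formed from PdCl2(PPh3)2 under CO) into the C11–I bond, CO insertion and capture of the acylpalladium by the cis C6 hydroxyl close the butenolide (ring O, C12, C11, C7, C6) without touching C6.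

Step 7
Reactants: 11 (5R)-5-[(2S)-3-[(tert-butyldimethylsilyl)oxy]-2-methylpropyl]-3-{[(4-methoxyphenyl)methoxy]methyl}furan-2(5H)-one
Product: 12 (5R)-5-[(2S)-3-hydroxy-2-methylpropyl]-3-{[(4-methoxyphenyl)methoxy]methyl}furan-2(5H)-one
Conditions: CSA (cat.), MeOH/CH2Cl2, 0 °C
Reagents that add atoms: none
Why: Acid-catalysed methanolysis removes the primary TBS ether selectively; the PMB ether and the butenolide are stable to these conditions.

Step 8
Reactants: 12 (5R)-5-[(2S)-3-hydroxy-2-methylpropyl]-3-{[(4-methoxyphenyl)methoxy]methyl}furan-2(5H)-one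
Product: 13 (2S)-3-[(2R)-4-{[(4-methoxyphenyl)methoxy]methyl}-5-oxo-2,5-dihydrofuran-2-yl]-2-methylpropanal
Conditions: DMP, NaHCO3, CH2Cl2, 0 °C to rt
Reagents that add atoms: none
Why: Dess–Martin oxidation under buffered, non-basic conditions should give the α-methyl aldehyde without epimerisation at C4 or at the butenolide γ-carbon C6; the aldehyde is used crude.

**Fragment B**

Step 9
Reactants: 14 (S)-lactic acid
Product: 15 (2S,5S)-2-tert-butyl-5-methyl-1,3-dioxolan-4-one
Conditions: pivalaldehyde, TsOH (cat.), pentane, reflux with water separator; crystallisation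
Reagents that add atoms: pivalaldehyde, CC(C)(C)C=O
Why: Acid-catalysed acetalisation of the α-hydroxy acid gives mainly the cis dioxolanone (purified by crystallisation), which stores the lactic acid configuration at the acetal carbon.

Step 10
Reactants: 15 (2S,5S)-2-tert-butyl-5-methyl-1,3-dioxolan-4-one
Product: 17 (2S,5R)-2-tert-butyl-5-methyl-5-(prop-2-en-1-yl)-1,3-dioxolan-4-one, via lithium enolate 16 (not isolated)
Conditions: LiN(i-Pr)2, THF, −78 °C; then allyl bromide, −78 to −30 °C
Reagents that add atoms: allyl bromide, C=CCBr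
Why: Alkylation with self-regeneration of the stereocentre: the planar lithium enolate is allylated on the face opposite the tert-butyl group, which sets the quaternary C10 with the (R) configuration of the target; the allyl group carries C9 and the masked C8.

Step 11
Reactants: 17 (2S,5R)-2-tert-butyl-5-methyl-5-(prop-2-en-1-yl)-1,3-dioxolan-4-one
Product: 18 (2R)-2-hydroxy-N-methoxy-N,2-dimethylpent-4-enamide
Conditions: MeNHOMe·HCl, i-PrMgCl, THF, −20 to 0 °C
Reagents that add atoms: N,O-dimethylhydroxylamine hydrochloride, CNOC.Cl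
Why: The magnesium amide of N,O-dimethylhydroxylamine opens the activated dioxolanone carbonyl and the hemiacetal released loses pivalaldehyde, a standard ester-to-Weinreb-amide conversion.

Step 12
Reactants: 18 (2R)-2-hydroxy-N-methoxy-N,2-dimethylpent-4-enamide
Product: 19 (3R)-3-hydroxy-3-methylhex-5-en-2-one
Conditions: MeMgBr (3 equiv), THF, 0 °C; aq. NH4Cl
Reagents that add atoms: methylmagnesium bromide, C[Mg]Br
Why: Weinreb ketone synthesis: one equivalent of MeMgBr deprotonates the tertiary hydroxyl and a second adds once to the chelated amide, giving the methyl ketone (C1 and C2).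

Step 13
Reactants: 19 (3R)-3-hydroxy-3-methylhex-5-en-2-one
Product: 20 (3R)-3-methyl-2-oxohex-5-en-3-yl acetate
Conditions: Ac2O, DMAP, Et3N, CH2Cl2, rt
Reagents that add atoms: acetic anhydride, CC(=O)OC(C)=O
Why: DMAP-catalysed acetylation of the tertiary α-ketol installs the C10 acetate at a stage where no other hydroxyl is present.

Step 14
Reactants: 20 (3R)-3-methyl-2-oxohex-5-en-3-yl acetate
Product: 21 (3R)-3-methyl-2-[(trimethylsilyl)oxy]hexa-1,5-dien-3-yl acetate
Conditions: TMSOTf, Et3N, CH2Cl2, 0 °C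
Reagents that add atoms: trimethylsilyl triflate, C[Si](C)(C)OS(=O)(=O)C(F)(F)F
Why: Soft enolisation with TMSOTf and Et3N: only the methyl group (C2) of the ketone carries α-hydrogens, the other α-carbon C10 being quaternary, so a single enol silane should form and the acetate is not enolised.

**Union and ring closure**

Step 15
Reactants: 13 (2S)-3-[(2R)-4-{[(4-methoxyphenyl)methoxy]methyl}-5-oxo-2,5-dihydrofuran-2-yl]-2-methylpropanal; 21 (3R)-3-methyl-2-[(trimethylsilyl)oxy]hexa-1,5-dien-3-yl acetate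
Product: 22 (4R,7S,8S)-7-hydroxy-9-[(2R)-4-{[(4-methoxyphenyl)methoxy]methyl}-5-oxo-2,5-dihydrofuran-2-yl]-4,8-dimethyl-5-oxonon-1-en-4-yl acetate
Conditions: BF3·OEt2, CH2Cl2, −78 °C; aq. NaHCO3
Reagents that add atoms: none
Why: Mukaiyama aldol addition through an open transition state joins C2 to C3; Felkin–Anh attack anti to the C5 methylene on the α-methyl aldehyde should favour the 3,4-syn (3S) β-hydroxy ketone, the remote C10 centre of the enol silane having little influence.

Step 16
Reactants: 22 (4R,7S,8S)-7-hydroxy-9-[(2R)-4-{[(4-methoxyphenyl)methoxy]methyl}-5-oxo-2,5-dihydrofuran-2-yl]-4,8-dimethyl-5-oxonon-1-en-4-yl acetate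
Product: 23 (4R,7S,8S)-9-[(2R)-4-{[(4-methoxyphenyl)methoxy]methyl}-5-oxo-2,5-dihydrofuran-2-yl]-4,8-dimethyl-5-oxo-7-[(triethylsilyl)oxy]non-1-en-4-yl acetate
Conditions: TESOTf, 2,6-lutidine, CH2Cl2, −78 °C
Reagents that add atoms: triethylsilyl triflate, CC[Si](CC)(CC)OS(=O)(=O)C(F)(F)F
Why: Silylation with TESOTf and 2,6-lutidine at low temperature protects the β-hydroxy ketone without retro-aldol or elimination, so that only the C8 hydroxyl will be free after ring closure.

Step 17
Reactants: 23 (4R,7S,8S)-9-[(2R)-4-{[(4-methoxyphenyl)methoxy]methyl}-5-oxo-2,5-dihydrofuran-2-yl]-4,8-dimethyl-5-oxo-7-[(triethylsilyl)oxy]non-1-en-4-yl acetate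
Product: 24 (4R,7S,8S)-9-[(2R)-4-(hydroxymethyl)-5-oxo-2,5-dihydrofuran-2-yl]-4,8-dimethyl-5-oxo-7-[(triethylsilyl)oxy]non-1-en-4-yl acetate
Conditions: DDQ, CH2Cl2/pH 7 buffer, 0 °C
Reagents that add atoms: none
Why: Oxidative cleavage of the PMB ether by DDQ under buffered conditions frees the allylic C13 hydroxyl and leaves the TES ether, the acetate and both alkenes intact.

Step 18
Reactants: 24 (4R,7S,8S)-9-[(2R)-4-(hydroxymethyl)-5-oxo-2,5-dihydrofuran-2-yl]-4,8-dimethyl-5-oxo-7-[(triethylsilyl)oxy]non-1-en-4-yl acetate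
Product: 25 (4R,7S,8S)-9-[(2R)-4-(bromomethyl)-5-oxo-2,5-dihydrofuran-2-yl]-4,8-dimethyl-5-oxo-7-[(triethylsilyl)oxy]non-1-en-4-yl acetate
Conditions: CBr4, PPh3, 2,6-lutidine, CH2Cl2, 0 °C
Reagents that add atoms: carbon tetrabromide, BrC(Br)(Br)Br
Why: Appel bromination converts the primary allylic alcohol into the bromide under neutral conditions; the ketone and the secondary silyl ether do not react.

Step 19
Reactants: 25 (4R,7S,8S)-9-[(2R)-4-(bromomethyl)-5-oxo-2,5-dihydrofuran-2-yl]-4,8-dimethyl-5-oxo-7-[(triethylsilyl)oxy]non-1-en-4-yl acetate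
Product: 27 (3R,6S,7S)-8-[(2R)-4-(bromomethyl)-5-oxo-2,5-dihydrofuran-2-yl]-3,7-dimethyl-1,4-dioxo-6-[(triethylsilyl)oxy]octan-3-yl acetate, via vicinal diol 26 (not isolated)
Conditions: OsO4 (2 mol %), NaIO4, 2,6-lutidine, dioxane/H2O, rt
Reagents that add atoms: osmium tetroxide, O=[Os](=O)(=O)=O, catalytic oxygen carrier reoxidised by sodium periodate, [Na+].[O-]I(=O)(=O)=O
Why: Lemieux–Johnson cleavage: OsO4 dihydroxylates the electron-rich terminal alkene much faster than the electron-poor trisubstituted butenolide double bond and NaIO4 cleaves the diol to the C8 aldehyde; 2,6-lutidine buffers the medium and the aldehyde is used at once.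

Step 20
Reactants: 27 (3R,6S,7S)-8-[(2R)-4-(bromomethyl)-5-oxo-2,5-dihydrofuran-2-yl]-3,7-dimethyl-1,4-dioxo-6-[(triethylsilyl)oxy]octan-3-yl acetate
Product: 29 (3aR,4S,6R,9S,10S,11aR)-4-hydroxy-6,10-dimethyl-3-methylidene-2,7-dioxo-9-[(triethylsilyl)oxy]dodecahydrocyclodeca[b]furan-6-yl acetate, via allylchromium dichloride 28 (not isolated)
Conditions: CrCl2 (10 equiv), THF, rt, slow addition of 27 (final 0.002 M), O2-free; aq. work-up
Reagents that add atoms: none
Why: Two equivalents of CrCl2 reduce the allylic C13–Br bond of 27 to the allylchromium dichloride 28 (trivalent chromium), whose γ-carbon C7 adds to the C8 aldehyde through a six-membered chair transition state (Cr–C13–C11=C7···C8=O) with transposition of the double bond to C11=C13. The closest known reaction type is the Nozaki–Hiyama–Kishi allylation, known for 3-(bromomethyl)furan-2(5H)-ones with aldehydes and, intramolecularly, for closing ten-membered germacrane rings. The ten-membered carbocycle (C1 to C10) closes in the 10-exo-trig mode at the aldehyde, leaving the lactone fused at C6–C7. C7 is controlled by C6 through the planar butenolide: the aldehyde, tethered through C5 on one face, should bond to the opposite face of C7 because only the trans junction allows the near-anti C5–C6–C7–C8 torsion that a ten-membered ring favours, whereas cis closure would eclipse this bond. C8 is controlled by the ring-locked E-type geometry of the allylmetal (C6 trans to C13): with C6 and the tether carbon C9 both equatorial in the chair, the 7,8-anti alcohol (8S) should result, which is the C8 epimer of the target and is inverted in step 21. The step needs aldehyde over C1 ketone selectivity (the seven-membered alternative), γ over α attack and ring closure over oligomerisation; these are secured by the aldehyde preference of allylchromium reagents reinforced by the quaternary C10 next to the ketone, by the cyclic transition state, and by high dilution.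

Step 21
Reactants: 29 (3aR,4S,6R,9S,10S,11aR)-4-hydroxy-6,10-dimethyl-3-methylidene-2,7-dioxo-9-[(triethylsilyl)oxy]dodecahydrocyclodeca[b]furan-6-yl acetate; 30 (2Z)-2-methylbut-2-enoic acid (angelic acid)
Product: 31 (3aS,4R,6R,9S,10S,11aR)-6-(acetyloxy)-6,10-dimethyl-3-methylidene-2,7-dioxo-9-[(triethylsilyl)oxy]dodecahydrocyclodeca[b]furan-4-yl (2Z)-2-methylbut-2-enoate
Conditions: PPh3, DIAD, toluene, 0 °C to rt
Reagents that add atoms: none
Why: Mitsunobu esterification: the C8 alkoxyphosphonium ion is displaced by angelate with inversion (8S to 8R), which gives the target configuration and, being non-basic, should avoid the isomerisation of the (Z)-ester to the tiglate seen with base-mediated acylations.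

Step 22
Reactants: 31 (3aS,4R,6R,9S,10S,11aR)-6-(acetyloxy)-6,10-dimethyl-3-methylidene-2,7-dioxo-9-[(triethylsilyl)oxy]dodecahydrocyclodeca[b]furan-4-yl (2Z)-2-methylbut-2-enoate
Product: 32 (3aS,4R,6R,9S,10S,11aR)-6-(acetyloxy)-9-hydroxy-6,10-dimethyl-3-methylidene-2,7-dioxododecahydrocyclodeca[b]furan-4-yl (2Z)-2-methylbut-2-enoate (CNP0141210.1)
Conditions: HF·pyridine, pyridine, THF, 0 °C
Reagents that add atoms: none
Why: Fluoride-driven cleavage of the secondary TES ether with buffered HF·pyridine should free the C3 hydroxyl without retro-aldol, elimination or attack on the esters and the α-methylene lactone.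

**Compound list**

1 | (R)-3-bromo-2-methylpropan-1-ol | BrC[C@H](C)CO | starting material
2 | (R)-(3-bromo-2-methylpropoxy)(tert-butyl)dimethylsilane | BrC[C@H](C)CO[Si](C)(C)C(C)(C)C | intermediate
3 | 1-methoxy-4-[(prop-2-yn-1-yloxy)methyl]benzene | C#CCOCc1ccc(OC)cc1 | starting material
4 | lithium acetylide of 3 | [Li]C#CCOCc1ccc(OC)cc1 | intermediate (not isolated)
5 | N-methoxy-4-[(4-methoxyphenyl)methoxy]-N-methylbut-2-ynamide | CON(C)C(=O)C#CCOCc1ccc(OC)cc1 | intermediate
6 | [(2R)-3-[(tert-butyldimethylsilyl)oxy]-2-methylpropyl]magnesium bromide | Br[Mg]C[C@H](C)CO[Si](C)(C)C(C)(C)C | intermediate (not isolated)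
7 | (6S)-7-[(tert-butyldimethylsilyl)oxy]-1-[(4-methoxyphenyl)methoxy]-6-methylhept-2-yn-4-one | COc1ccc(COCC#CC(=O)C[C@H](C)CO[Si](C)(C)C(C)(C)C)cc1 | intermediate
8 | (4R,6S)-7-[(tert-butyldimethylsilyl)oxy]-1-[(4-methoxyphenyl)methoxy]-6-methylhept-2-yn-4-ol | COc1ccc(COCC#C[C@H](O)C[C@H](C)CO[Si](C)(C)C(C)(C)C)cc1 | intermediate
9 | sodium cyclic vinylalanate from 8 (five-membered O6–Al–C11=C7–C6 ring, two 2-methoxyethoxy groups on Al) | [Na+].COCCO[Al-]1(OCCOC)O[C@H](C[C@H](C)CO[Si](C)(C)C(C)(C)C)C=C1COCc1ccc(OC)cc1 | intermediate (not isolated)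
10 | (2Z,4R,6S)-7-[(tert-butyldimethylsilyl)oxy]-2-iodo-1-[(4-methoxyphenyl)methoxy]-6-methylhept-2-en-4-ol | COc1ccc(COC/C(I)=C/[C@H](O)C[C@H](C)CO[Si](C)(C)C(C)(C)C)cc1 | intermediate
11 | (5R)-5-[(2S)-3-[(tert-butyldimethylsilyl)oxy]-2-methylpropyl]-3-{[(4-methoxyphenyl)methoxy]methyl}furan-2(5H)-one | COc1ccc(COCC2=C[C@@H](C[C@H](C)CO[Si](C)(C)C(C)(C)C)OC2=O)cc1 | intermediate
12 | (5R)-5-[(2S)-3-hydroxy-2-methylpropyl]-3-{[(4-methoxyphenyl)methoxy]methyl}furan-2(5H)-one | COc1ccc(COCC2=C[C@@H](C[C@H](C)CO)OC2=O)cc1 | intermediate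
13 | (2S)-3-[(2R)-4-{[(4-methoxyphenyl)methoxy]methyl}-5-oxo-2,5-dihydrofuran-2-yl]-2-methylpropanal | COc1ccc(COCC2=C[C@@H](C[C@H](C)C=O)OC2=O)cc1 | intermediate
14 | (S)-lactic acid | C[C@H](O)C(=O)O | starting material
15 | (2S,5S)-2-tert-butyl-5-methyl-1,3-dioxolan-4-one | C[C@@H]1O[C@H](C(C)(C)C)OC1=O | intermediate
16 | lithium (2S)-2-tert-butyl-5-methyl-1,3-dioxol-4-olate | CC1=C(O[Li])O[C@@H](C(C)(C)C)O1 | intermediate (not isolated)
17 | (2S,5R)-2-tert-butyl-5-methyl-5-(prop-2-en-1-yl)-1,3-dioxolan-4-one | C[C@]1(CC=C)O[C@H](C(C)(C)C)OC1=O | intermediate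
18 | (2R)-2-hydroxy-N-methoxy-N,2-dimethylpent-4-enamide | CON(C)C(=O)[C@](C)(O)CC=C | intermediate
19 | (3R)-3-hydroxy-3-methylhex-5-en-2-one | CC(=O)[C@](C)(O)CC=C | intermediate
20 | (3R)-3-methyl-2-oxohex-5-en-3-yl acetate | CC(=O)[C@](C)(OC(C)=O)CC=C | intermediate
21 | (3R)-3-methyl-2-[(trimethylsilyl)oxy]hexa-1,5-dien-3-yl acetate | C=C(O[Si](C)(C)C)[C@](C)(OC(C)=O)CC=C | intermediate
22 | (4R,7S,8S)-7-hydroxy-9-[(2R)-4-{[(4-methoxyphenyl)methoxy]methyl}-5-oxo-2,5-dihydrofuran-2-yl]-4,8-dimethyl-5-oxonon-1-en-4-yl acetate | COc1ccc(COCC2=C[C@@H](C[C@H](C)[C@@H](O)CC(=O)[C@](C)(OC(C)=O)CC=C)OC2=O)cc1 | intermediate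
23 | (4R,7S,8S)-9-[(2R)-4-{[(4-methoxyphenyl)methoxy]methyl}-5-oxo-2,5-dihydrofuran-2-yl]-4,8-dimethyl-5-oxo-7-[(triethylsilyl)oxy]non-1-en-4-yl acetate | COc1ccc(COCC2=C[C@@H](C[C@H](C)[C@@H](O[Si](CC)(CC)CC)CC(=O)[C@](C)(OC(C)=O)CC=C)OC2=O)cc1 | intermediate
24 | (4R,7S,8S)-9-[(2R)-4-(hydroxymethyl)-5-oxo-2,5-dihydrofuran-2-yl]-4,8-dimethyl-5-oxo-7-[(triethylsilyl)oxy]non-1-en-4-yl acetate | OCC1=C[C@@H](C[C@H](C)[C@@H](O[Si](CC)(CC)CC)CC(=O)[C@](C)(OC(C)=O)CC=C)OC1=O | intermediate
25 | (4R,7S,8S)-9-[(2R)-4-(bromomethyl)-5-oxo-2,5-dihydrofuran-2-yl]-4,8-dimethyl-5-oxo-7-[(triethylsilyl)oxy]non-1-en-4-yl acetate | BrCC1=C[C@@H](C[C@H](C)[C@@H](O[Si](CC)(CC)CC)CC(=O)[C@](C)(OC(C)=O)CC=C)OC1=O | intermediate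
26 | (4R,7S,8S)-9-[(2R)-4-(bromomethyl)-5-oxo-2,5-dihydrofuran-2-yl]-1,2-dihydroxy-4,8-dimethyl-5-oxo-7-[(triethylsilyl)oxy]nonan-4-yl acetate (both epimers at the new carbinol) | BrCC1=C[C@@H](C[C@H](C)[C@@H](O[Si](CC)(CC)CC)CC(=O)[C@](C)(OC(C)=O)CC(O)CO)OC1=O | intermediate (not isolated)
27 | (3R,6S,7S)-8-[(2R)-4-(bromomethyl)-5-oxo-2,5-dihydrofuran-2-yl]-3,7-dimethyl-1,4-dioxo-6-[(triethylsilyl)oxy]octan-3-yl acetate | BrCC1=C[C@@H](C[C@H](C)[C@@H](O[Si](CC)(CC)CC)CC(=O)[C@](C)(OC(C)=O)CC=O)OC1=O | intermediate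
28 | allylchromium dichloride from 27 (CrCl2 unit on C13, trivalent chromium) | Cl[Cr](Cl)CC1=C[C@@H](C[C@H](C)[C@@H](O[Si](CC)(CC)CC)CC(=O)[C@](C)(OC(C)=O)CC=O)OC1=O | intermediate (not isolated)
29 | (3aR,4S,6R,9S,10S,11aR)-4-hydroxy-6,10-dimethyl-3-methylidene-2,7-dioxo-9-[(triethylsilyl)oxy]dodecahydrocyclodeca[b]furan-6-yl acetate (trans lactone, 8S alcohol in the plan numbering) | C=C1C(=O)O[C@@H]2C[C@H](C)[C@@H](O[Si](CC)(CC)CC)CC(=O)[C@](C)(OC(C)=O)C[C@H](O)[C@@H]12 | intermediate
30 | (2Z)-2-methylbut-2-enoic acid (angelic acid) | C/C=C(/C)C(=O)O | starting material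
31 | (3aS,4R,6R,9S,10S,11aR)-6-(acetyloxy)-6,10-dimethyl-3-methylidene-2,7-dioxo-9-[(triethylsilyl)oxy]dodecahydrocyclodeca[b]furan-4-yl (2Z)-2-methylbut-2-enoate | C=C1C(=O)O[C@@H]2C[C@H](C)[C@@H](O[Si](CC)(CC)CC)CC(=O)[C@](C)(OC(C)=O)C[C@@H](OC(=O)/C(C)=C\C)[C@@H]12 | intermediate
32 | (3aS,4R,6R,9S,10S,11aR)-6-(acetyloxy)-9-hydroxy-6,10-dimethyl-3-methylidene-2,7-dioxododecahydrocyclodeca[b]furan-4-yl (2Z)-2-methylbut-2-enoate | C=C1C(=O)O[C@@H]2C[C@H](C)[C@@H](O)CC(=O)[C@](C)(OC(C)=O)C[C@@H](OC(=O)/C(C)=C\C)[C@@H]12 | target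

**Step count**

Total: 22 steps. Longest linear sequence: 15 steps (steps 1, 3 to 8 and 15 to 22).

**Steps most likely to fail**

1. Step 20. Intermolecular allylation (oligomerisation) may outrun closure of the ten-membered ring, or the aldehyde may add to the face of C7 cis to C5. The fallback sets out from 11 and 20 and returns at 32; it makes the C7–C8 bond between two fragments and closes the ring at C2–C3 instead. DDQ on 11 would give (5R)-5-[(2S)-3-[(tert-butyldimethylsilyl)oxy]-2-methylpropyl]-3-(hydroxymethyl)furan-2(5H)-one F1, and CBr4/PPh3 the corresponding 3-(bromomethyl)butenolide F2. Ozonolysis of 20 (O3, CH2Cl2, −78 °C; Me2S) would give (3R)-3-methyl-1,4-dioxopentan-3-yl acetate F3. CrCl2-mediated allylation of F3 by F2 in THF, where attack anti to the C6 substituent of the butenolide is the normal course, should give the open-chain 7,8-anti alcohol F4. Mitsunobu reaction of F4 with 30 (PPh3, DIAD) would give the 8R angelate F5, HF·pyridine the primary alcohol F6, and DMP the keto aldehyde F7. Intramolecular aldol addition of the methyl ketone to the C3 aldehyde (Cy2BCl, Et3N, Et2O, high dilution) would then close the ring and give 32.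

2. Step 21. Elimination of the activated C8 oxygen toward C7 (conjugated diene) or C9, or participation of the C10 acetate, may take the place of SN2 inversion at a hindered ring carbon. The fallback sets out from 29 and returns at 31; it separates activation from displacement. ClCH2SO2Cl, pyridine, CH2Cl2, 0 °C would give the C8 chloromethanesulfonate of 29 F8, which is displaced with inversion by cesium (Z)-2-methylbut-2-enoate with 18-crown-6 in toluene at 60 °C.

3. Step 15. Facial selectivity may be poor, because the two non-hydrogen α-substituents of aldehyde 13 (a methyl and a methylene group) differ little in size. The fallback sets out from 20 and 13 and returns at 22; it replaces substrate control by reagent control in a boron aldol reaction. Ipc2BCl (whichever enantiomer leads to 22), Et3N, Et2O, 0 °C would convert 20 into the enol diisopinocampheylborinate of 20 F9, which adds to 13 at −78 °C through a cyclic transition state; work-up with H2O2 in pH 7 buffer/MeOH gives 22. Which enantiomer of the borane reinforces the Felkin preference is not settled here.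

**Further compounds**

F1 | step 20 | (5R)-5-[(2S)-3-[(tert-butyldimethylsilyl)oxy]-2-methylpropyl]-3-(hydroxymethyl)furan-2(5H)-one | OCC1=C[C@@H](C[C@H](C)CO[Si](C)(C)C(C)(C)C)OC1=O
F2 | step 20 | (5R)-3-(bromomethyl)-5-[(2S)-3-[(tert-butyldimethylsilyl)oxy]-2-methylpropyl]furan-2(5H)-one | BrCC1=C[C@@H](C[C@H](C)CO[Si](C)(C)C(C)(C)C)OC1=O
F3 | step 20 | (3R)-3-methyl-1,4-dioxopentan-3-yl acetate | CC(=O)[C@](C)(OC(C)=O)CC=O
F4 | step 20 | open-chain 7,8-anti alcohol (8S) from F2 and F3: trans-4,5-disubstituted 3-methylidene lactone with the C8 carbinol side chain, C2–C3 not yet joined | C=C1C(=O)O[C@H](C[C@H](C)CO[Si](C)(C)C(C)(C)C)[C@H]1[C@@H](O)C[C@@](C)(OC(C)=O)C(C)=O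
F5 | step 20 | 8R angelate of F4 (C8 inverted) | C=C1C(=O)O[C@H](C[C@H](C)CO[Si](C)(C)C(C)(C)C)[C@H]1[C@H](OC(=O)/C(C)=C\C)C[C@@](C)(OC(C)=O)C(C)=O
F6 | step 20 | primary C3 alcohol from F5 (TBS removed) | C=C1C(=O)O[C@H](C[C@H](C)CO)[C@H]1[C@H](OC(=O)/C(C)=C\C)C[C@@](C)(OC(C)=O)C(C)=O
F7 | step 20 | keto aldehyde from F6 (C3 aldehyde, C1 methyl ketone) | C=C1C(=O)O[C@H](C[C@H](C)C=O)[C@H]1[C@H](OC(=O)/C(C)=C\C)C[C@@](C)(OC(C)=O)C(C)=O
F8 | step 21 | C8 chloromethanesulfonate of 29 | C=C1C(=O)O[C@@H]2C[C@H](C)[C@@H](O[Si](CC)(CC)CC)CC(=O)[C@](C)(OC(C)=O)C[C@H](OS(=O)(=O)CCl)[C@@H]12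
F9 | step 15 | enol diisopinocampheylborinate of 20 (from Ipc2BCl; the SMILES omits the stereocentres of the Ipc groups) | C=C(OB(C1CC2CC(C1C)C2(C)C)C1CC2CC(C1C)C2(C)C)[C@](C)(OC(C)=O)CC=C
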